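The constants were hidden, so I set out to read one from the runs.

| setting | noon | spring | autumn | south | west |
|---|---|---|---|---|---|
| starting material | 0.050 M | 0.050 M | 0.10 M | 0.050 M | 0.050 M |
| partner | 0.020 M (fed, over 12 h) | 0.045 M (fed, over 12 h) | 0.030 M (fed, over 12 h) | 0.0300 M (fed, over 12 h) | 0.0300 M |
| protic impurity | 1 mM | 1 mM | 1 mM | 1.00 mM | 1.00 mM |
| remark | run made earlier; the fed solution adds 0.20 times the starting volume | run made earlier; the fed solution adds 0.20 times the starting volume | run made earlier; the fed solution adds 0.20 times the starting volume | the fed solution adds 0.20 times the starting volume | everything together at the start, the whole solution of partner included, so that from the start the volume is larger by 0.20 times the starting volume |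
| time |  |  |  | 12 h | 50 h |

| run | time / h | product / % |
|---|---|---|
| noon | 1.00 | 0.1 |
| noon | 1.50 | 0 |
| noon | 2.50 | 0.4 |
| noon | 4.00 | 0.6 |
| noon | 8.00 | 4.2 |
| noon | 12.0 | 8.3 |
| spring | 1.00 | 0 |
| spring | 1.50 | 0 |
| spring | 2.50 | 0.4 |
| spring | 4.00 | 1.4 |
| spring | 8.00 | 7.8 |
| spring | 12.0 | 18.3 |
| autumn | 1.00 | 0 |
| autumn | 3.00 | 0.1 |
| autumn | 6.00 | 2.5 |
| autumn | 8.00 | 4.9 |
| autumn | 12.0 | 11.4 |

(each reading ± 0.3 percentage points)

- charges are per starting volume, the dose included; the dosed solution carries all of it

- the winner by amount of product, in percent of the starting material charged; "neither" if no more than 2 percentage points parts them (south / west / neither)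
- how much product is there at the end, in percent of the starting material charged: south
- how much product is there at the end, in percent of the starting material charged: west

From the noon run to the spring run, the partner charge rose by a factor of 2.25 and product at 12.0 h by 2.20, so I took the coupling as first order in partner. Interpolating on the charge gave 12.3% for south. The autumn run, with the partner charge of south and 0.10 M of starting material, made 1.85 times as much product in concentration as that interpolated figure, so I took first order in starting material too. The impurity I treated as a correction, 1.00 mM taken off 0.0300 M of partner.

By its last reading the spring run had made 9.15 mM of product per starting volume, at a mean c(partner) near 15.8 mM, which gave a first constant of 1.06 /M/h. West starts diluted, with c(starting material) at 41.7 mM and c(partner), after the impurity, at 24.2 mM. The integrated second-order law for unequal concentrations then gave 45.5%.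

That average was the weak link: the spring run still read 0% at 1.50 h, and the average took those early hours in with the rest. I reforged it from the last two readings. Around 10.0 h product rose by 1.31 mM/h, with 6.53 mM made and c(partner) at 25.7 mM. This gave 1.18 /M/h, the coupling constant, meaning product made per hour, per starting volume, divided by the starting material left per starting volume and by c(partner). As a reading it put west at 47.0%, and I committed to that.

The forecast began "The runs read as simple bimolecular coupling" and gave 12.6% (11.5% to 13.8%) for south and 45% (34% to 54%) for west, so its winner was west; mine stood lower for south and higher for west. The flasks gave 12.5% in south and 47.6% in west.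

    starting material ⇌ intermediate A (K = 16.0, k = 6.60 × 10⁻⁴ /s)
    partner + intermediate C → product (k = 3.90 × 10⁻⁴ /M/s)
    partner + protic impurity → quenched reagent (k = 0.0450 /M/s)
    intermediate A → intermediate C (k = 6.20 × 10⁻⁵ /s)
    intermediate B ⇌ intermediate D (K = 0.390, k = 3.30 × 10⁻⁶ /s)
    starting material + partner → intermediate B (k = 5.50 × 10⁻⁵ /M/s)

In west, the step from intermediate A to intermediate C had a half-life of 3.1 h at 50.0 h, against 20 h for intermediate C in its coupling with partner at 0.299 h. At 50.0 h in west, intermediate C, the resting state, held 52.1% of the starting material charged. With 1.18 /M/h, the same law gives 38.9% for west at 30 h, where the flask holds 38.2%. For west with 0.12 M of partner it gives 98.0%, where that flask holds 96.9%.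

(The runs stem from a simulated flask with made-up constants, noise included.)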